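Ring B, with C5 and the C8 methyl group, comes from (R)-carvone, and everything rests on closing ring A last at C3–C4. The key step exploits the quaternary carbon C4 of ring A, which bears CH3 and CH2OH and sits next to the carvone stereocentre C5. Hydrogen-atom transfer to a silyloxymethyl-substituted vinyl group gives the tertiary C4 radical. Its 6-endo addition to a vinyl sulfone builds the C3–C4 bond, ring A and the C4 stereocentre in one operation. The precursor is carvone carrying an allylic OTBS group, a methyl group on C10 and, anti to the C5 side chain, a 2-(phenylsulfonyl)allyl arm. The C9 ketone later directs C6, C8, C9 and the side chain.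

Key step: step 9

Remarks on the chemistry:
- **Numbering.** Labdane numbers are used throughout: ring A = C1–C5 and C10, ring B = C5–C10, chain = C11–C16. β is the face of the C10 methyl group.
- **C2 epimers.** Compounds 15–24 are carried as C2 epimer mixtures. This centre disappears in step 17.
- **Source of the bromide.** Bromide 12 has sulfur on the central allyl carbon, so it is built from phenyl vinyl sulfone and formaldehyde. An allyl sulfone with sulfur on a terminal carbon cannot give it.
- **Order of the early steps.** The allylic oxygen is installed and silylated before the vinyl sulfone is present, so the sulfone never meets methoxide.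
- **C9 stereochemistry.** Any group delivered to C9 arrives from the open α face. C11 is therefore attached to an sp2 C9, and hydrogen is added last.

Step 1
Reactants: 1 (R)-(−)-carvone
Product: 2 (5R)-5-(3-chloroprop-1-en-2-yl)-2-methylcyclohex-2-en-1-one
Conditions: Ca(OCl)2, CO2 (s), CH2Cl2/H2O, 0 °C
Reagents that add atoms: calcium hypochlorite, [Ca+2].[O-]Cl.[O-]Cl
Why: Ene-type allylic chlorination with HOCl attacks only the electron-rich 1,1-disubstituted alkene and leaves the enone and C5 untouched.

Step 2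
Reactants: 2 allylic chloride
Product: 3 (5R)-5-(3-acetoxyprop-1-en-2-yl)-2-methylcyclohex-2-en-1-one
Conditions: KOAc, Bu4NI (cat.), DMF, 60 °C
Reagents that add atoms: potassium acetate, [K+].CC([O-])=O
Why: SN2 displacement of the primary allylic chloride by acetate.

Step 3
Reactants: 3 allylic acetate
Product: 4 (5R)-5-(3-hydroxyprop-1-en-2-yl)-2-methylcyclohex-2-en-1-one
Conditions: K2CO3 (cat.), MeOH, 0 °C
Reagents that add atoms: none
Why: Base-catalysed transesterification frees the allylic alcohol at a stage where no base-sensitive vinyl sulfone is present.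

Step 4
Reactants: 4 allylic alcohol
Product: 5 (5R)-5-[3-(tert-butyldimethylsilyloxy)prop-1-en-2-yl]-2-methylcyclohex-2-en-1-one
Conditions: TBSCl, imidazole, CH2Cl2, rt
Reagents that add atoms: TBSCl, CC(C)(C)[Si](C)(C)Cl
Why: Standard imidazole-promoted silylation of a primary alcohol.

Step 5
Reactants: 5 silyl ether; 6 iodomethane
Product: 8 (5R,6RS)-5-[3-(tert-butyldimethylsilyloxy)prop-1-en-2-yl]-2,6-dimethylcyclohex-2-en-1-one, via lithium dienolate 7 (not isolated)
Conditions: LDA, THF, −78 °C; MeI, −78 → 0 °C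
Reagents that add atoms: iodomethane (6), CI
Why: Kinetic α′-deprotonation and SN2 methylation of the cross-conjugated enolate; the epimer ratio at the new centre (C10) is irrelevant because it is planarised again in step 8.

Step 6
Reactants: 9 phenyl vinyl sulfone; 10 formaldehyde
Product: 11 2-(phenylsulfonyl)prop-2-en-1-ol
Conditions: 37% aq. HCHO, DABCO (cat.), THF/H2O, rt
Reagents that add atoms: formaldehyde (10), C=O
Why: Morita–Baylis–Hillman hydroxymethylation places the new carbon on the sulfonyl-bearing vinyl carbon, which gives the 2-sulfonylallyl connectivity directly.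

Step 7
Reactants: 11 allylic alcohol
Product: 12 2-(phenylsulfonyl)allyl bromide (3-bromo-2-(phenylsulfonyl)prop-1-ene)
Conditions: PBr3, Et2O, 0 °C
Reagents that add atoms: phosphorus tribromide, BrP(Br)Br
Why: SN2 conversion of a primary allylic alcohol into the bromide through its phosphite ester.

Step 8
Reactants: 8 methyl ketone; 12 2-(phenylsulfonyl)allyl bromide
Product: 14 (5S,6S)-5-[3-(tert-butyldimethylsilyloxy)prop-1-en-2-yl]-2,6-dimethyl-6-[2-(phenylsulfonyl)prop-2-en-1-yl]cyclohex-2-en-1-one, via lithium enolate 13 (not isolated)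
Conditions: LDA, THF/DMPU, −78 → −30 °C; 12, −78 °C
Reagents that add atoms: none
Why: Enolate alkylation (SN2 and SN2′ give the same product with this allyl unit) occurs on the face anti to the C5 side chain, which sets C10 with its methyl group cis and the sulfonylallyl arm trans to that chain.

Step 9
Reactants: 14 dialkylated carvone
Product: 15 trans-octalone with C9 ketone, Δ7, 8-CH3, 10β-CH3, 5α-H, 4β-CH3, 4α-CH2OTBS and 2ξ-SO2Ph
Conditions: Fe(acac)3 (30 mol %), PhSiH3 (slow addition), EtOH, 0.01 M, 60 °C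
Reagents that add atoms: none
Why: An iron hydride formed from Fe(acac)3 and PhSiH3 delivers a hydrogen atom to the CH2 terminus of the electron-rich 1,1-disubstituted alkene, the resulting nucleophilic tertiary C4 radical adds to the unsubstituted terminus (C3) of the vinyl sulfone, and the α-sulfonyl radical at C2 is reduced by Fe(II) and protonated by ethanol. The closest known reaction type is the iron-catalysed reductive olefin coupling (metal-hydride HAT followed by Giese addition) in its intramolecular form. Ring A closes in the 6-endo-trig mode, since the 5-exo path would require attack at the sulfonyl-bearing carbon C2, against both polarity and steric demand. The trans ring fusion follows from C5 and C10, whose two arms are trans on ring B and both equatorial, and C4 is controlled by the rotamer of the planar radical about C4–C5: the larger CH2OTBS group lies next to H5 and becomes equatorial (α), while the methyl group lies next to the crowded C5–C10 bond and becomes axial (β). C2 forms without control and is erased in step 17. The step needs hydrogen-atom transfer to the donor alkene only, which the electron-poor character of the enone and the vinyl sulfone secures, and it needs ring closure to outrun a second hydrogen transfer, which high dilution and slow addition of the silane secure; the enone cannot capture the radical, as that would give a four-membered or a strained bridged ring.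

Step 10
Reactants: 15 enone sulfone
Product: 16 6,8-dienol silyl ether (9-OTBS, C8=C9 and C6=C7)
Conditions: TBSOTf, Et3N, CH2Cl2, 0 °C
Reagents that add atoms: TBSOTf, CC(C)(C)[Si](C)(C)OS(=O)(=O)C(F)(F)F
Why: Soft enolisation; because C10 is quaternary, only γ-deprotonation at C6 is possible, which gives the linear dienol silyl ether.

Step 11
Reactants: 16 dienol silyl ether
Product: 17 6α-hydroxy-Δ7-9-one
Conditions: mCPBA, CH2Cl2/hexane, −20 °C; aq. work-up
Reagents that add atoms: mCPBA, OOC(=O)c1cccc(Cl)c1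
Why: Vinylogous Rubottom oxidation, in which the peracid attacks the accessible C6=C7 end of the dienol ether from the α face, opposite the axial methyl groups on C4 and C10, and collapse restores the enone with the equatorial 6α-OH, which is also the more stable epimer.

Step 12
Reactants: 17 γ-hydroxy enone
Product: 18 6α-OTBS enone
Conditions: TBSOTf, 2,6-lutidine, CH2Cl2, 0 °C
Reagents that add atoms: TBSOTf, CC(C)(C)[Si](C)(C)OS(=O)(=O)C(F)(F)F
Why: Silyl triflate silylation of a hindered secondary alcohol, needed so that only 8-OH is acylated in step 14.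

Step 13
Reactants: 18 enone
Product: 20 8α-hydroxy-8β-methyl-9-ketone, via 8α-hydroperoxide 19 (not isolated)
Conditions: Mn(dpm)3 (10 mol %), PhSiH3, O2 (1 atm), i-PrOH, 0 °C; then P(OEt)3
Reagents that add atoms: dioxygen, O=O
Why: Mukaiyama-type reductive α-hydroxylation of an enone (Mn–H HAT to C7, O2 capture at C8, phosphite reduction), with O2 approaching C8 from the α face because the β face is blocked by the syn-axial C10 methyl group.

Step 14
Reactants: 20 α-ketol; 21 diethylphosphonoacetic acid
Product: 22 8α-(diethylphosphonoacetoxy)-9-ketone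
Conditions: 21, DCC, DMAP (cat.), CH2Cl2, rt
Reagents that add atoms: diethylphosphonoacetic acid (21), OC(=O)CP(=O)(OCC)OCC
Why: Steglich esterification; the activated phosphonoacetic acid acylates hindered tertiary alcohols, and the other two hydroxyl groups are masked.

Step 15
Reactants: 22 phosphonoacetate
Product: 23 Δ9(11)-butenolide (C12 carbonyl, 8α-O, C9=C11)
Conditions: NaH, THF, 0 → 50 °C
Reagents that add atoms: none
Why: Intramolecular Horner–Wadsworth–Emmons olefination, in which the five-membered tether carries the phosphonate carbanion to the hindered, non-enolisable C9 ketone and forms C9=C11.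

Step 16
Reactants: 23 butenolide
Product: 24 saturated trans-fused 12,8α-olide with 9α-H
Conditions: H2 (5 bar), Pd/C, EtOAc, rt
Reagents that add atoms: none
Why: Heterogeneous syn-hydrogenation from the α face, since the β face of C9=C11 is shielded by the axial methyl groups on C8 and C10; this sets 9α-H with C11 equatorial.

Step 17
Reactants: 24 lactone sulfone
Product: 25 desulfonylated lactone (C2 = CH2)
Conditions: 6% Na(Hg), Na2HPO4, MeOH/THF, −10 °C → rt
Reagents that add atoms: none
Why: Reductive desulfonylation by electron transfer, placed here because no enone, ketol or butenolide remains that could be reduced.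

Step 18
Reactants: 25 lactone
Product: 26 8α,12-diol
Conditions: LiAlH4, THF, 0 °C
Reagents that add atoms: none
Why: Hydride reduction of the lactone to the diol; silyl ethers are inert.

Step 19
Reactants: 26 diol
Product: 27 12-iodo-8α-ol
Conditions: I2, PPh3, imidazole, CH2Cl2, 0 °C
Reagents that add atoms: iodine, II
Why: Appel-type (Garegg–Samuelsson) iodination is selective for the primary alcohol, and low temperature with imidazole buffering holds back ether formation by 8-OH.

Step 20
Reactants: 27 iodo alcohol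
Product: 28 12-iodide with 8α-OTES, 6α-OTBS and 4α-CH2OTBS
Conditions: TESOTf, 2,6-lutidine, CH2Cl2, −78 → 0 °C
Reagents that add atoms: TESOTf, CC[Si](CC)(CC)OS(=O)(=O)C(F)(F)F
Why: Silyl triflate silylation of the tertiary alcohol removes the acidic proton and the internal nucleophile before metalation.

Step 21
Reactants: 29 1,1-diethoxybut-2-yne
Product: 31 (E)-1,1-diethoxy-3-iodobut-2-ene, via vinylzirconocene 30 (not isolated)
Conditions: Cp2Zr(H)Cl, THF, rt; I2, 0 °C
Reagents that add atoms: iodine, II; zirconocene chloride hydride (zirconium only in 30), [H][Zr](Cl)(C1C=CC=C1)C1C=CC=C1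
Why: Hydrozirconation (syn addition, zirconium on the less hindered methyl-bearing alkyne carbon) followed by iodinolysis with retention gives the (E)-vinyl iodide.

Step 22
Reactants: 28 alkyl iodide; 31 vinyl iodide
Product: 34 (13E)-enal with C15 as aldehyde carbon, via alkylzinc iodide 32 (not isolated), via diethyl acetal 33 (not isolated)
Conditions: Zn dust, LiCl, THF, 40 °C; 31, Pd(dppf)Cl2 (5 mol %), rt; aq. oxalic acid, THF, 0 °C
Reagents that add atoms: water, O; zinc (only in 32), [Zn]
Why: Negishi sp3–sp2 cross-coupling with retention of alkene geometry forms C12–C13 and fixes the (13E) alkene, and the labile allylic acetal is hydrolysed in the acidic work-up.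

Step 23
Reactants: 34 enal; 35 4-methylfuran-2(5H)-one
Product: 38 tris-silylated target with (13E,15Z) side chain, via silyloxyfuran 36 (not isolated), via aldol silyl ether 37 (not isolated)
Conditions: 35, TBSOTf, i-Pr2NEt, CH2Cl2, 0 °C; 34, −78 → 0 °C; DBU, 0 °C → rt
Reagents that add atoms: 4-methylfuran-2(5H)-one (35), CC1=CC(=O)OC1; TBSOTf (silicon only in 36 and 37), CC(C)(C)[Si](C)(C)OS(=O)(=O)C(F)(F)F
Why: Vinylogous Mukaiyama aldol addition of the silyloxyfuran at its C5 followed by E1cB loss of silanolate, which favours the (Z)-ylidene isomer with the chain turned away from the ring methyl group.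

Step 24
Reactants: 38 tris-silyl ether
Product: 39 target CNP0126806.1
Conditions: HF·pyridine, pyridine, THF, 0 °C → rt
Reagents that add atoms: none
Why: Fluoride-mediated cleavage of all three silyl ethers under buffered conditions that spare the tertiary alcohol and the ylidene butenolide.

Compound list
1 | (R)-(−)-carvone | CC1=CC[C@H](CC1=O)C(C)=C | starting material
2 | (5R)-5-(3-chloroprop-1-en-2-yl)-2-methylcyclohex-2-en-1-one | CC1=CC[C@H](CC1=O)C(=C)CCl | intermediate
3 | (5R)-5-(3-acetoxyprop-1-en-2-yl)-2-methylcyclohex-2-en-1-one | CC1=CC[C@H](CC1=O)C(=C)COC(C)=O | intermediate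
4 | (5R)-5-(3-hydroxyprop-1-en-2-yl)-2-methylcyclohex-2-en-1-one | CC1=CC[C@H](CC1=O)C(=C)CO | intermediate
5 | (5R)-5-[3-(TBSO)prop-1-en-2-yl]-2-methylcyclohex-2-en-1-one | CC1=CC[C@H](CC1=O)C(=C)CO[Si](C)(C)C(C)(C)C | intermediate
6 | iodomethane | CI | starting material
7 | lithium cross-conjugated dienolate of 5 | [Li]OC1=C[C@H](C(=C)CO[Si](C)(C)C(C)(C)C)CC=C1C | intermediate
8 | (5R,6RS)-5-[3-(TBSO)prop-1-en-2-yl]-2,6-dimethylcyclohex-2-en-1-one | O=C1C(C)=CC[C@@H](C(=C)CO[Si](C)(C)C(C)(C)C)C1C | intermediate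
9 | phenyl vinyl sulfone | C=CS(=O)(=O)c1ccccc1 | starting material
10 | formaldehyde | C=O | starting material
11 | 2-(phenylsulfonyl)prop-2-en-1-ol | OCC(=C)S(=O)(=O)c1ccccc1 | intermediate
12 | 2-(phenylsulfonyl)allyl bromide | BrCC(=C)S(=O)(=O)c1ccccc1 | intermediate
13 | lithium enolate of 8 | [Li]OC1=C(C)[C@H](C(=C)CO[Si](C)(C)C(C)(C)C)CC=C1C | intermediate
14 | (5S,6S)-5-[3-(TBSO)prop-1-en-2-yl]-2,6-dimethyl-6-[2-(phenylsulfonyl)prop-2-en-1-yl]cyclohex-2-en-1-one (key-step precursor) | O=C1C(C)=CC[C@@H](C(=C)CO[Si](C)(C)C(C)(C)C)[C@]1(C)CC(=C)S(=O)(=O)c1ccccc1 | intermediate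
15 | trans-octalone, 9-one, Δ7, 4α-CH2OTBS, 4β-CH3, 10β-CH3, 5α-H, 2ξ-SO2Ph (key-step product) | O=C1C(C)=CC[C@@H]2[C@]1(C)CC(S(=O)(=O)c1ccccc1)C[C@@]2(C)CO[Si](C)(C)C(C)(C)C | intermediate
16 | 9-(TBSO)-6,8-diene | CC(C)(C)[Si](C)(C)OC1=C(C)C=C[C@@H]2[C@]1(C)CC(S(=O)(=O)c1ccccc1)C[C@@]2(C)CO[Si](C)(C)C(C)(C)C | intermediate
17 | 6α-hydroxy-Δ7-9-one | O=C1C(C)=C[C@H](O)[C@@H]2[C@]1(C)CC(S(=O)(=O)c1ccccc1)C[C@@]2(C)CO[Si](C)(C)C(C)(C)C | intermediate
18 | 6α-(TBSO)-Δ7-9-one | O=C1C(C)=C[C@H](O[Si](C)(C)C(C)(C)C)[C@@H]2[C@]1(C)CC(S(=O)(=O)c1ccccc1)C[C@@]2(C)CO[Si](C)(C)C(C)(C)C | intermediate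
19 | 8α-hydroperoxy-8β-methyl-9-ketone | O=C1[C@](C)(OO)C[C@H](O[Si](C)(C)C(C)(C)C)[C@@H]2[C@]1(C)CC(S(=O)(=O)c1ccccc1)C[C@@]2(C)CO[Si](C)(C)C(C)(C)C | intermediate
20 | 8α-hydroxy-8β-methyl-9-ketone | O=C1[C@](C)(O)C[C@H](O[Si](C)(C)C(C)(C)C)[C@@H]2[C@]1(C)CC(S(=O)(=O)c1ccccc1)C[C@@]2(C)CO[Si](C)(C)C(C)(C)C | intermediate
21 | diethylphosphonoacetic acid | OC(=O)CP(=O)(OCC)OCC | starting material
22 | 8α-(diethylphosphonoacetoxy)-9-ketone | O=C1[C@](C)(OC(=O)CP(=O)(OCC)OCC)C[C@H](O[Si](C)(C)C(C)(C)C)[C@@H]2[C@]1(C)CC(S(=O)(=O)c1ccccc1)C[C@@]2(C)CO[Si](C)(C)C(C)(C)C | intermediate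
23 | Δ9(11)-12,8α-butenolide | O=C1O[C@]2(C)C[C@H](O[Si](C)(C)C(C)(C)C)[C@@H]3[C@](C)(CC(S(=O)(=O)c4ccccc4)C[C@@]3(C)CO[Si](C)(C)C(C)(C)C)C2=C1 | intermediate
24 | saturated 12,8α-olide, 9α-H, 2ξ-SO2Ph | O=C1O[C@]2(C)C[C@H](O[Si](C)(C)C(C)(C)C)[C@@H]3[C@](C)(CC(S(=O)(=O)c4ccccc4)C[C@@]3(C)CO[Si](C)(C)C(C)(C)C)[C@H]2C1 | intermediate
25 | saturated 12,8α-olide without sulfone | O=C1O[C@]2(C)C[C@H](O[Si](C)(C)C(C)(C)C)[C@@H]3[C@](C)(CCC[C@@]3(C)CO[Si](C)(C)C(C)(C)C)[C@H]2C1 | intermediate
26 | 8α,12-diol | OCC[C@@H]1[C@@]2(C)CCC[C@@](C)(CO[Si](C)(C)C(C)(C)C)[C@@H]2[C@@H](O[Si](C)(C)C(C)(C)C)C[C@@]1(C)O | intermediate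
27 | 12-iodo-8α-ol | ICC[C@@H]1[C@@]2(C)CCC[C@@](C)(CO[Si](C)(C)C(C)(C)C)[C@@H]2[C@@H](O[Si](C)(C)C(C)(C)C)C[C@@]1(C)O | intermediate
28 | 12-iodide, 8α-OTES | ICC[C@@H]1[C@@]2(C)CCC[C@@](C)(CO[Si](C)(C)C(C)(C)C)[C@@H]2[C@@H](O[Si](C)(C)C(C)(C)C)C[C@@]1(C)O[Si](CC)(CC)CC | intermediate
29 | 1,1-diethoxybut-2-yne | CC#CC(OCC)OCC | starting material
30 | (E)-vinylzirconocene chloride | CCOC(OCC)\C=C(/C)[Zr](Cl)(C1C=CC=C1)C1C=CC=C1 | intermediate
31 | (E)-1,1-diethoxy-3-iodobut-2-ene | CCOC(OCC)\C=C(/C)I | intermediate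
32 | C12 alkylzinc iodide | I[Zn]CC[C@@H]1[C@@]2(C)CCC[C@@](C)(CO[Si](C)(C)C(C)(C)C)[C@@H]2[C@@H](O[Si](C)(C)C(C)(C)C)C[C@@]1(C)O[Si](CC)(CC)CC | intermediate
33 | (13E)-C15 diethyl acetal | CCOC(OCC)\C=C(/C)CC[C@@H]1[C@@]2(C)CCC[C@@](C)(CO[Si](C)(C)C(C)(C)C)[C@@H]2[C@@H](O[Si](C)(C)C(C)(C)C)C[C@@]1(C)O[Si](CC)(CC)CC | intermediate
34 | (13E)-C15 enal | O=C\C=C(/C)CC[C@@H]1[C@@]2(C)CCC[C@@](C)(CO[Si](C)(C)C(C)(C)C)[C@@H]2[C@@H](O[Si](C)(C)C(C)(C)C)C[C@@]1(C)O[Si](CC)(CC)CC | intermediate
35 | 4-methylfuran-2(5H)-one | CC1=CC(=O)OC1 | starting material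
36 | 2-(TBSO)-4-methylfuran | Cc1coc(O[Si](C)(C)C(C)(C)C)c1 | intermediate
37 | C15-OTBS vinylogous aldol adduct (C15, C16 unassigned) | CC1=CC(=O)OC1C(O[Si](C)(C)C(C)(C)C)\C=C(/C)CC[C@@H]1[C@@]2(C)CCC[C@@](C)(CO[Si](C)(C)C(C)(C)C)[C@@H]2[C@@H](O[Si](C)(C)C(C)(C)C)C[C@@]1(C)O[Si](CC)(CC)CC | intermediate
38 | tris-silylated target | CC1=CC(=O)O/C1=C\C=C(/C)CC[C@@H]1[C@@]2(C)CCC[C@@](C)(CO[Si](C)(C)C(C)(C)C)[C@@H]2[C@@H](O[Si](C)(C)C(C)(C)C)C[C@@]1(C)O[Si](CC)(CC)CC | intermediate
39 | CNP0126806.1 | CC1=CC(=O)O/C1=C\C=C(/C)CC[C@@H]1[C@@]2(C)CCC[C@@](C)(CO)[C@@H]2[C@@H](O)C[C@@]1(C)O | target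

Total step count: 24
Longest linear sequence: 21 steps from (R)-carvone (steps 1–5, 8–20, 22–24)

Steps most likely to fail

**Step 9.**
- *What may go wrong:* the planar C4 radical may close with little preference between its two rotamers about C4–C5, giving poor facial selectivity at C4. It may also pick up a second hydrogen atom before ring closure, and the metal hydride may slowly reduce the enone.
- *Fallback:* it sets out from 1 and comes back at 15. It makes the same radical by homolytic epoxide opening instead of hydrogen-atom transfer. Carvone 1 is methylated (LDA, 6) to 6-methylcarvone F1 and alkylated with 12 (LDA) to the dialkylated carvone F2. mCPBA epoxidises only the isopropenyl group to the side-chain epoxide F3, and both epimers serve. Cp2TiCl (Cp2TiCl2, Mn, collidine hydrochloride, THF) opens the epoxide to the tertiary C4 radical, which now carries a very bulky CH2O–Ti group that should reinforce the equatorial preference. 6-Endo closure onto the vinyl sulfone gives the hydroxymethyl octalone F4, and TBSCl/imidazole then gives 15.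

**Step 15.**
- *What may go wrong:* the stabilised phosphonate carbanion may fail to add to a ketone flanked by two fully substituted carbons, so that ester cleavage or ketol rearrangement takes over.
- *Fallback:* it sets out from 20 and comes back at 23. It replaces the olefination by an aldol addition followed by dehydration. Acetylation (Ac2O, DMAP, Et3N) gives the 8α-acetoxy ketone F5. LiHMDS in THF at −78 °C brings about the intramolecular acetate aldol addition from the α face to give the cis-fused 9β-hydroxy lactone F6. SOCl2/pyridine then removes the tertiary alcohol toward C11 to give 23.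

**Step 11.**
- *What may go wrong:* the peracid may attack the more electron-rich C8=C9 enol ether bond instead of C6=C7, which loses the regioselectivity, or it may approach from the β face.
- *Fallback:* it sets out from 16 and comes back at 17. It uses a cycloaddition whose termini can only be C6 and C9. Photooxygenation (O2, tetraphenylporphyrin, hν, CH2Cl2, −78 °C) adds singlet oxygen to the α face of the diene to give the 6α,9α-endoperoxide F7. Reduction of the O–O bond with PPh3 and collapse of the silyl hemiketal then give 17.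

Further compounds
F1 | step 9 | 6-methylcarvone (C6 epimers) | O=C1C(C)=CC[C@@H](C(C)=C)C1C
F2 | step 9 | (5,6-trans-armed) 6-methyl-6-[2-(phenylsulfonyl)allyl]carvone | O=C1C(C)=CC[C@@H](C(C)=C)[C@]1(C)CC(=C)S(=O)(=O)c1ccccc1
F3 | step 9 | side-chain epoxide of F2 (epoxide carbon unassigned) | O=C1C(C)=CC[C@@H](C2(C)CO2)[C@]1(C)CC(=C)S(=O)(=O)c1ccccc1
F4 | step 9 | 4α-hydroxymethyl octalone sulfone | O=C1C(C)=CC[C@@H]2[C@]1(C)CC(S(=O)(=O)c1ccccc1)C[C@@]2(C)CO
F5 | step 15 | 8α-acetoxy-9-ketone | O=C1[C@](C)(OC(C)=O)C[C@H](O[Si](C)(C)C(C)(C)C)[C@@H]2[C@]1(C)CC(S(=O)(=O)c1ccccc1)C[C@@]2(C)CO[Si](C)(C)C(C)(C)C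
F6 | step 15 | cis-fused 9β-hydroxy-12,8α-olide | O=C1O[C@]2(C)C[C@H](O[Si](C)(C)C(C)(C)C)[C@@H]3[C@](C)(CC(S(=O)(=O)c4ccccc4)C[C@@]3(C)CO[Si](C)(C)C(C)(C)C)[C@]2(O)C1
F7 | step 11 | 6α,9α-epidioxy-9β-(TBSO)-Δ7 compound | CC1=C[C@@H]2OO[C@@]1(O[Si](C)(C)C(C)(C)C)[C@@]3(C)CC(S(=O)(=O)c4ccccc4)C[C@@](C)(CO[Si](C)(C)C(C)(C)C)[C@H]23
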